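The biaryl bond divides the target into two olivil-type oxolanes made by one annulation. In the key step ring A (O1, C2–C5; its C2 arene belongs to the biaryl) forms from a cinnamaldehyde (C2=C3) and dihydroxyacetone (O1–C5–C4): amine-catalysed oxa-Michael addition makes O1–C2 and the enamine aldol makes C3–C4. The feature exploited is the cis relation of the exocyclic carbons on C3 and C4 (CH2OH and benzylic CH2): the second CH2OH arm of the ketone traps the C3 formyl group as a temporary cis-fused lactol ring, which fixes the C4 carbinol centre. The lactol is then opened, its CH2–O carbon arylated via a spiro-epoxide, and Suzuki coupling joins the halves.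

Key step: step 2

Remark: in each oxolane the atoms are called O1, C2 (aryl-bearing CH), C3 (CH bearing CH2OH), C4 (carbinol carbon) and C5 (CH2); ring A is the oxolane whose C2 arene lies in the biaryl, ring B the other one.
Remark: compounds 1, 2, 4, 9, 13 and 19 are taken to be commercial.
Remark: 1,3-dihydroxyacetone 4 is charged as the monomeric ketone. A solid sample that has associated on storage is first stirred in the reaction solvent with the acid co-catalyst until it has reverted to the monomer, and equivalents refer to the monomer.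

Step 1
Reactants: 1 4-(benzyloxy)-3-bromo-5-methoxybenzaldehyde; 2 (triphenyl-λ5-phosphanylidene)acetaldehyde
Product: 3 (2E)-3-[4-(benzyloxy)-3-bromo-5-methoxyphenyl]prop-2-enal
Conditions: 2 (1.2 equiv), toluene, 80 °C
Reagents that add atoms: none
Why: Wittig olefination with a stabilised formyl ylide should give the E-enal under thermodynamic control of the oxaphosphetane.

Step 2
Reactants: 3 (2E)-3-[4-(benzyloxy)-3-bromo-5-methoxyphenyl]prop-2-enal; 4 1,3-dihydroxyacetone
Product: 6 (3aS,6S,6aR)-6-[4-(benzyloxy)-3-bromo-5-methoxyphenyl]tetrahydro-1H,3H-furo[3,4-c]furan-1,3a(4H)-diol (lactol of ring A; both C1 epimers), via hydroxy aldehyde 5 (not isolated)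
Conditions: 4 (1.2 equiv), (S)-2-[diphenyl(trimethylsilyloxy)methyl]pyrrolidine (20 mol %), PhCO2H (20 mol %), CHCl3, rt
Reagents that add atoms: none
Why: Enal 3 condenses with the amine to an s-trans E-iminium ion whose top face is covered by the CPh2(OSiMe3) group, so a primary hydroxyl of ketone 4 adds reversibly to the β-carbon from the open Si face (oxa-Michael, forms O1–C2, C2 = S), and the enamine so formed attacks the ketone carbon (aldol, forms C3–C4) before hydrolysis releases aldehyde 5. The closest known reaction is the iminium–enamine oxa-Michael/aldol/hemiacetalisation domino of enals with 1,3-dihydroxyacetone, of which β-aryl enals are expected to be the slower members. The oxolane closes in the aldol step in a 5-exo-trig (5-enolexo) mode and the temporary lactol ring closes by 5-exo-trig addition of the second CH2OH arm to the formyl group. C3 is placed trans to the aryl group, kinetically by approach anti to the catalyst shield and thermodynamically because the α-formyl centre can epimerise. C4 is fixed by the lactol: only the aldol epimer with the CH2OH arm cis to the formyl group can close the cis-fused dioxabicyclo[3.3.0]octane, and since the oxa-Michael and aldol steps are reversible the material should funnel into it, giving the cis C3-carbon/C4-carbon and trans C3-carbon/C4-OH pattern of the target. The selectivity needed is conjugate O-addition over acetal formation, and a C4 configuration that an open aldol with a simple benzyl hydroxymethyl ketone would not secure (OH cis to CHO would be favoured there); the symmetric two-armed ketone and the lactol sink provide both.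

Step 3
Reactants: 6 lactol of ring A
Product: 7 (3R,4R,5S)-5-[4-(benzyloxy)-3-bromo-5-methoxyphenyl]-4-ethenyl-3-(hydroxymethyl)oxolan-3-ol
Conditions: Ph3PCH3Br (4 equiv), KOtBu (3.8 equiv), THF, 0 °C to rt
Reagents that add atoms: methyltriphenylphosphonium bromide C[P+](c1ccccc1)(c1ccccc1)c1ccccc1.[Br-]
Why: Wittig methylenation of the ring-opened aldehyde tautomer of the lactol should open the temporary ring, mask C3–CHO as a vinyl group and free the primary hydroxyl on the future benzylic carbon without touching a stereocentre.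

Step 4
Reactants: 7 vinyl diol of ring A
Product: 8 (3R,6S,7R)-6-[4-(benzyloxy)-3-bromo-5-methoxyphenyl]-7-ethenyl-1,5-dioxaspiro[2.4]heptane
Conditions: NaH (2.2 equiv), THF, 0 °C; then 1-(4-methylbenzenesulfonyl)imidazole (1.05 equiv), 0 °C to rt
Reagents that add atoms: none
Why: One-pot sulfonylation of the primary alkoxide followed by 3-exo-tet Williamson closure by the tertiary alkoxide should give the spiro-epoxide with C4 unchanged, because the C4–O bond is never broken.

Step 5
Reactants: 8 spiro-epoxide of ring A; 9 1-(benzyloxy)-4-bromo-2-methoxybenzene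
Product: 11 (3S,4R,5S)-5-[4-(benzyloxy)-3-bromo-5-methoxyphenyl]-3-{[4-(benzyloxy)-3-methoxyphenyl]methyl}-4-ethenyloxolan-3-ol, via arylmagnesium bromide 10 (not isolated)
Conditions: 9 (3 equiv), Mg, THF, reflux; then CuI (10 mol %), 8, THF, −30 to 0 °C
Reagents that add atoms: none
Why: Copper-catalysed Grignard opening of the 2,2-disubstituted oxirane at its CH2 carbon (SN2) should install the benzyl arene and leave C4 with the configuration set in step 2, the aryl bromide of 8 being inert to ArMgBr at this temperature.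

Step 6
Reactants: 11 bromide of the A half
Product: 12 (3S,4R,5S)-5-[4-(benzyloxy)-3-methoxy-5-(4,4,5,5-tetramethyl-1,3,2-dioxaborolan-2-yl)phenyl]-3-{[4-(benzyloxy)-3-methoxyphenyl]methyl}-4-ethenyloxolan-3-ol
Conditions: B2pin2 (1.3 equiv), Pd(dppf)Cl2 (5 mol %), KOAc, 1,4-dioxane, 90 °C
Reagents that add atoms: bis(pinacolato)diboron CC1(C)OB(OC1(C)C)B1OC(C)(C)C(C)(C)O1
Why: Miyaura borylation of the aryl bromide should tolerate the tertiary alcohol, the benzyl ethers and the unactivated vinyl group.

Step 7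
Reactants: 13 4-(benzyloxy)-3-methoxybenzaldehyde; 2 (triphenyl-λ5-phosphanylidene)acetaldehyde
Product: 14 (2E)-3-[4-(benzyloxy)-3-methoxyphenyl]prop-2-enal
Conditions: 2 (1.2 equiv), toluene, 80 °C
Reagents that add atoms: none
Why: The same stabilised-ylide Wittig olefination as in step 1 should give the E-enal.

Step 8
Reactants: 14 (2E)-3-[4-(benzyloxy)-3-methoxyphenyl]prop-2-enal; 4 1,3-dihydroxyacetone
Product: 16 (3aS,6S,6aR)-6-[4-(benzyloxy)-3-methoxyphenyl]tetrahydro-1H,3H-furo[3,4-c]furan-1,3a(4H)-diol (lactol of ring B; both C1 epimers), via hydroxy aldehyde 15 (not isolated)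
Conditions: 4 (1.2 equiv), (S)-2-[diphenyl(trimethylsilyloxy)methyl]pyrrolidine (20 mol %), PhCO2H (20 mol %), CHCl3, rt
Reagents that add atoms: none
Why: The same oxa-Michael/aldol/hemiacetalisation domino as in step 2 should set C2 (S) by Si-face addition to the iminium ion, C3 trans to the aryl group and C4 through the cis-fused lactol trap.

Step 9
Reactants: 16 lactol of ring B
Product: 17 (3R,4R,5S)-5-[4-(benzyloxy)-3-methoxyphenyl]-4-ethenyl-3-(hydroxymethyl)oxolan-3-ol
Conditions: Ph3PCH3Br (4 equiv), KOtBu (3.8 equiv), THF, 0 °C to rt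
Reagents that add atoms: methyltriphenylphosphonium bromide C[P+](c1ccccc1)(c1ccccc1)c1ccccc1.[Br-]
Why: Wittig methylenation of the lactol should open the temporary ring as in step 3.

Step 10
Reactants: 17 vinyl diol of ring B
Product: 18 (3R,6S,7R)-6-[4-(benzyloxy)-3-methoxyphenyl]-7-ethenyl-1,5-dioxaspiro[2.4]heptane
Conditions: NaH (2.2 equiv), THF, 0 °C; then 1-(4-methylbenzenesulfonyl)imidazole (1.05 equiv), 0 °C to rt
Reagents that add atoms: none
Why: Selective primary sulfonylation and Williamson closure should give the spiro-epoxide with retention at C4, as in step 4.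

Step 11
Reactants: 19 2-bromo-6-methoxyphenol
Product: 20 2-bromo-4-iodo-6-methoxyphenol
Conditions: N-iodosuccinimide (1.05 equiv), MeCN, 0 °C to rt
Reagents that add atoms: N-iodosuccinimide O=C1CCC(=O)N1I
Why: Electrophilic aromatic iodination should go to the only free position para to the hydroxyl group, both ortho positions being blocked.

Step 12
Reactants: 20 2-bromo-4-iodo-6-methoxyphenol
Product: 21 2-(benzyloxy)-1-bromo-5-iodo-3-methoxybenzene
Conditions: BnBr, K2CO3, DMF, rt
Reagents that add atoms: benzyl bromide BrCc1ccccc1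
Why: Williamson O-benzylation of the phenoxide.

Step 13
Reactants: 18 spiro-epoxide of ring B; 21 2-(benzyloxy)-1-bromo-5-iodo-3-methoxybenzene
Product: 23 (3S,4R,5S)-5-[4-(benzyloxy)-3-methoxyphenyl]-3-{[4-(benzyloxy)-3-bromo-5-methoxyphenyl]methyl}-4-ethenyloxolan-3-ol, via arylmagnesium chloride 22 (not isolated)
Conditions: 21 (3 equiv), iPrMgCl·LiCl, THF, −20 °C; then CuI (10 mol %), 18, −30 to 0 °C
Reagents that add atoms: none
Why: Iodine–magnesium exchange is much faster than bromine–magnesium exchange, so the Grignard reagent should form para to OBn with the bromide (meta to Mg, no aryne path) intact, and copper-catalysed SN2 opening of the oxirane CH2 then keeps C4.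

Step 14
Reactants: 12 boronate of the A half; 23 bromide of the B half
Product: 24 tetra-O-benzyl bis-ethenyl biaryl (12 and 23 joined through the carbons that carried Bpin and Br; all six stereocentres unchanged)
Conditions: Pd(OAc)2 (5 mol %), SPhos (10 mol %), K3PO4, toluene/H2O (10:1), 90 °C
Reagents that add atoms: none
Why: Suzuki–Miyaura coupling with a bulky electron-rich biarylphosphine should join the two ortho-oxygenated electron-rich arenes, transmetalation being faster than Heck insertion of the unactivated vinyl groups.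

Step 15
Reactants: 24 tetra-O-benzyl bis-ethenyl biaryl
Product: 26 tetra-O-benzyl ether of the target (both ethenyl groups converted to CH2OH), via dialdehyde 25 (not isolated)
Conditions: O3, CH2Cl2/MeOH (4:1), −78 °C; then NaBH4, −78 to 0 °C
Reagents that add atoms: ozone [O-][O+]=O
Why: Ozonolysis should cleave the two monosubstituted alkenes much faster than it attacks the alkoxyarenes, and immediate cold borohydride reduction of the α-stereogenic β-hydroxy aldehydes should prevent epimerisation at C3.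

Step 16
Reactants: 26 tetra-O-benzyl ether of the target
Product: 27 CNP0269573.1 (target)
Conditions: H2 (1 atm), Pd/C (10 % palladium on carbon), EtOAc/MeOH, rt, stopped at full O-debenzylation
Reagents that add atoms: none
Why: Hydrogenolysis of aryl benzyl ethers under neutral conditions at 1 atm is faster than cleavage of the cyclic benzylic C2–O1 bonds, so the four phenols should be freed with both oxolanes intact.

Compound list
1 | 4-(benzyloxy)-3-bromo-5-methoxybenzaldehyde | COc1cc(C=O)cc(Br)c1OCc1ccccc1 | starting material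
2 | (triphenyl-λ5-phosphanylidene)acetaldehyde | O=CC=P(c1ccccc1)(c1ccccc1)c1ccccc1 | starting material
3 | (2E)-3-[4-(benzyloxy)-3-bromo-5-methoxyphenyl]prop-2-enal | COc1cc(/C=C/C=O)cc(Br)c1OCc1ccccc1 | intermediate
4 | 1,3-dihydroxyacetone | OCC(=O)CO | starting material
5 | (2S,3R,4R)-2-[4-(benzyloxy)-3-bromo-5-methoxyphenyl]-4-hydroxy-4-(hydroxymethyl)oxolane-3-carbaldehyde | OC[C@@]1(O)CO[C@H](c2cc(OC)c(OCc3ccccc3)c(Br)c2)[C@H]1C=O | intermediate
6 | (3aS,6S,6aR)-6-[4-(benzyloxy)-3-bromo-5-methoxyphenyl]tetrahydro-1H,3H-furo[3,4-c]furan-1,3a(4H)-diol (C1 epimers) | C1[C@@]2(O)CO[C@H](c3cc(OC)c(OCc4ccccc4)c(Br)c3)[C@H]2C(O)O1 | intermediate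
7 | (3R,4R,5S)-5-[4-(benzyloxy)-3-bromo-5-methoxyphenyl]-4-ethenyl-3-(hydroxymethyl)oxolan-3-ol | OC[C@@]1(O)CO[C@H](c2cc(OC)c(OCc3ccccc3)c(Br)c2)[C@H]1C=C | intermediate
8 | (3R,6S,7R)-6-[4-(benzyloxy)-3-bromo-5-methoxyphenyl]-7-ethenyl-1,5-dioxaspiro[2.4]heptane | C1[C@@]2(O1)CO[C@H](c3cc(OC)c(OCc4ccccc4)c(Br)c3)[C@H]2C=C | intermediate
9 | 1-(benzyloxy)-4-bromo-2-methoxybenzene | COc1cc(Br)ccc1OCc1ccccc1 | starting material
10 | [4-(benzyloxy)-3-methoxyphenyl]magnesium bromide | COc1cc([Mg]Br)ccc1OCc1ccccc1 | intermediate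
11 | (3S,4R,5S)-5-[4-(benzyloxy)-3-bromo-5-methoxyphenyl]-3-{[4-(benzyloxy)-3-methoxyphenyl]methyl}-4-ethenyloxolan-3-ol | COc1cc(C[C@@]2(O)CO[C@H](c3cc(OC)c(OCc4ccccc4)c(Br)c3)[C@H]2C=C)ccc1OCc1ccccc1 | intermediate
12 | (3S,4R,5S)-5-[4-(benzyloxy)-3-methoxy-5-(4,4,5,5-tetramethyl-1,3,2-dioxaborolan-2-yl)phenyl]-3-{[4-(benzyloxy)-3-methoxyphenyl]methyl}-4-ethenyloxolan-3-ol | COc1cc(C[C@@]2(O)CO[C@H](c3cc(OC)c(OCc4ccccc4)c(B5OC(C)(C)C(C)(C)O5)c3)[C@H]2C=C)ccc1OCc1ccccc1 | intermediate
13 | 4-(benzyloxy)-3-methoxybenzaldehyde | COc1cc(C=O)ccc1OCc1ccccc1 | starting material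
14 | (2E)-3-[4-(benzyloxy)-3-methoxyphenyl]prop-2-enal | COc1cc(/C=C/C=O)ccc1OCc1ccccc1 | intermediate
15 | (2S,3R,4R)-2-[4-(benzyloxy)-3-methoxyphenyl]-4-hydroxy-4-(hydroxymethyl)oxolane-3-carbaldehyde | OC[C@@]1(O)CO[C@H](c2ccc(OCc3ccccc3)c(OC)c2)[C@H]1C=O | intermediate
16 | (3aS,6S,6aR)-6-[4-(benzyloxy)-3-methoxyphenyl]tetrahydro-1H,3H-furo[3,4-c]furan-1,3a(4H)-diol (C1 epimers) | C1[C@@]2(O)CO[C@H](c3ccc(OCc4ccccc4)c(OC)c3)[C@H]2C(O)O1 | intermediate
17 | (3R,4R,5S)-5-[4-(benzyloxy)-3-methoxyphenyl]-4-ethenyl-3-(hydroxymethyl)oxolan-3-ol | OC[C@@]1(O)CO[C@H](c2ccc(OCc3ccccc3)c(OC)c2)[C@H]1C=C | intermediate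
18 | (3R,6S,7R)-6-[4-(benzyloxy)-3-methoxyphenyl]-7-ethenyl-1,5-dioxaspiro[2.4]heptane | C1[C@@]2(O1)CO[C@H](c3ccc(OCc4ccccc4)c(OC)c3)[C@H]2C=C | intermediate
19 | 2-bromo-6-methoxyphenol | COc1cccc(Br)c1O | starting material
20 | 2-bromo-4-iodo-6-methoxyphenol | COc1cc(I)cc(Br)c1O | intermediate
21 | 2-(benzyloxy)-1-bromo-5-iodo-3-methoxybenzene | COc1cc(I)cc(Br)c1OCc1ccccc1 | intermediate
22 | [4-(benzyloxy)-3-bromo-5-methoxyphenyl]magnesium chloride | COc1cc([Mg]Cl)cc(Br)c1OCc1ccccc1 | intermediate
23 | (3S,4R,5S)-5-[4-(benzyloxy)-3-methoxyphenyl]-3-{[4-(benzyloxy)-3-bromo-5-methoxyphenyl]methyl}-4-ethenyloxolan-3-ol | COc1cc(C[C@@]2(O)CO[C@H](c3ccc(OCc4ccccc4)c(OC)c3)[C@H]2C=C)cc(Br)c1OCc1ccccc1 | intermediate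
24 | tetra-O-benzyl bis-ethenyl biaryl (halves 11 and 23 joined at the former C–Br carbons) | COc1cc(C[C@@]2(O)CO[C@H](c3cc(OC)c(OCc7ccccc7)c(-c4cc(C[C@@]5(O)CO[C@H](c6ccc(OCc7ccccc7)c(OC)c6)[C@H]5C=C)cc(OC)c4OCc4ccccc4)c3)[C@H]2C=C)ccc1OCc1ccccc1 | intermediate
25 | tetra-O-benzyl biaryl dialdehyde (each ethenyl group of 24 replaced by CHO) | COc1cc(C[C@@]2(O)CO[C@H](c3cc(OC)c(OCc7ccccc7)c(-c4cc(C[C@@]5(O)CO[C@H](c6ccc(OCc7ccccc7)c(OC)c6)[C@H]5C=O)cc(OC)c4OCc4ccccc4)c3)[C@H]2C=O)ccc1OCc1ccccc1 | intermediate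
26 | tetra-O-benzyl ether of the target | COc1cc(C[C@@]2(O)CO[C@H](c3cc(OC)c(OCc7ccccc7)c(-c4cc(C[C@@]5(O)CO[C@H](c6ccc(OCc7ccccc7)c(OC)c6)[C@H]5CO)cc(OC)c4OCc4ccccc4)c3)[C@H]2CO)ccc1OCc1ccccc1 | intermediate
27 | CNP0269573.1 (5,5′-linked dimer of two (2S,3R,4S)-olivil units) | COc1cc(C[C@@]2(O)CO[C@H](c3cc(OC)c(O)c(-c4cc(C[C@@]5(O)CO[C@H](c6ccc(O)c(OC)c6)[C@H]5CO)cc(OC)c4O)c3)[C@H]2CO)ccc1O | target

Total step count: 16. Longest linear sequence: 9 steps (steps 1–6, then 14–16).

Steps most likely to fail

Step 2. The conjugate addition of a primary hydroxyl to the electron-rich β-aryl iminium ion is reversible and may stay on the side of enal 3, so that the enamine needed for ring closure is never populated and the ketone is lost to self-aldolisation. The fallback builds the same lactol stepwise from aldehyde 1 and returns at lactol 6. Aldehyde 1 is homologated with ethyl diazoacetate and catalytic SnCl2 (Roskamp reaction) to ethyl 3-[4-(benzyloxy)-3-bromo-5-methoxyphenyl]-3-oxopropanoate F1. Noyori hydrogenation with RuCl2[(S)-BINAP] should give ethyl (3R)-3-[4-(benzyloxy)-3-bromo-5-methoxyphenyl]-3-hydroxypropanoate F2. Its dilithium dianion (LiN(iPr)2, 2.2 equiv, THF, −78 °C) should add to 2,2-dimethyl-1,3-dioxan-5-one anti to the carbinol substituent (Fráter–Seebach aldol) to give ethyl (2R,3R)-3-[4-(benzyloxy)-3-bromo-5-methoxyphenyl]-3-hydroxy-2-(5-hydroxy-2,2-dimethyl-1,3-dioxan-5-yl)propanoate F3, in which C3 is set and C4 is still prochiral. Camphorsulfonic acid in wet CH2Cl2 then removes the acetonide, lactonises one CH2OH arm and closes the oxolane by benzylic substitution with the other. These reversible steps should converge on the cis-fused (3aS,6S,6aR)-6-[4-(benzyloxy)-3-bromo-5-methoxyphenyl]-3a-hydroxytetrahydro-1H,3H-furo[3,4-c]furan-1-one F4, with the aryl group on the convex face. Reduction with iBu2AlH at −78 °C gives lactol 6.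

Step 3. Under the strongly basic unstabilised ylide the ring-opened β-alkoxy aldehyde may fragment by retro-aldol cleavage of the C3–C4 bond, or lose its C3 configuration by enolisation, before it is olefinated. The fallback sets out from lactol 6 and returns at vinyl diol 7. Seyferth–Gilbert homologation with dimethyl (1-diazo-2-oxopropyl)phosphonate and K2CO3 in MeOH at 0 °C (weakly basic) should give (3R,4R,5S)-5-[4-(benzyloxy)-3-bromo-5-methoxyphenyl]-4-ethynyl-3-(hydroxymethyl)oxolan-3-ol F5. Semihydrogenation with H2 over Pd/CaCO3 poisoned with Pb(OAc)2, in the presence of quinoline, then gives 7.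

Step 16. Once a phenol is unmasked, the cyclic benzylic C2–O1 bonds become 4-hydroxybenzyl ethers and may be hydrogenolysed in competition with the remaining O-benzyl groups, opening the oxolanes. The fallback sets out from 26 and gives 27 directly by single-electron debenzylation with lithium 4,4′-di-tert-butylbiphenylide in THF at −78 °C. The electron enters the unsubstituted benzyl rings and expels phenoxide, a far better leaving group than the ring alkoxide, so the oxolanes should survive; no new compound is made.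

Further compounds
F1 | step 2 | ethyl 3-[4-(benzyloxy)-3-bromo-5-methoxyphenyl]-3-oxopropanoate | CCOC(=O)CC(=O)c1cc(OC)c(OCc2ccccc2)c(Br)c1
F2 | step 2 | ethyl (3R)-3-[4-(benzyloxy)-3-bromo-5-methoxyphenyl]-3-hydroxypropanoate | CCOC(=O)C[C@@H](O)c1cc(OC)c(OCc2ccccc2)c(Br)c1
F3 | step 2 | ethyl (2R,3R)-3-[4-(benzyloxy)-3-bromo-5-methoxyphenyl]-3-hydroxy-2-(5-hydroxy-2,2-dimethyl-1,3-dioxan-5-yl)propanoate | CCOC(=O)[C@H]([C@@H](O)c1cc(OC)c(OCc2ccccc2)c(Br)c1)C1(O)COC(C)(C)OC1
F4 | step 2 | (3aS,6S,6aR)-6-[4-(benzyloxy)-3-bromo-5-methoxyphenyl]-3a-hydroxytetrahydro-1H,3H-furo[3,4-c]furan-1-one | C1[C@@]2(O)CO[C@H](c3cc(OC)c(OCc4ccccc4)c(Br)c3)[C@H]2C(=O)O1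
F5 | step 3 | (3R,4R,5S)-5-[4-(benzyloxy)-3-bromo-5-methoxyphenyl]-4-ethynyl-3-(hydroxymethyl)oxolan-3-ol | OC[C@@]1(O)CO[C@H](c2cc(OC)c(OCc3ccccc3)c(Br)c2)[C@H]1C#C
F0 | step 16 | none | none
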